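**Assumptions and remarks on the chemistry**

- Assumption: 2-(benzyloxy)-N-methoxy-N-methylacetamide (2) is taken to be a catalogue compound; if it has to be made, it is one amidation from benzyloxyacetyl chloride.
- The structures of 7 and 10 are consistent with the target. The free ring carbon of 7 becomes C8a, and its two hydroxyls become O5 and O8.
- The free hydroquinone is kept in 7 on purpose. Masking the ortho oxygen (for example as a methyl ether, lost as methanol in an anodic para-methoxyphenol oxidation) would rule out ordinary cyclodehydration. It would also raise the potential needed and narrow the window against oxidation of the diketone enolate.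
- The way to 7 avoids a photochemical acylation of a quinone with an alpha-benzyloxy aldehyde: the excited quinone should abstract the benzylic ether hydrogen in competition, and the alpha-alkoxy acyl radical loses CO readily. The ring A oxygens are carried as methyl ethers through an ionic C–C bond formation instead, and the para pair is unveiled oxidatively.
- Compound 7 should be kept away from acid and used soon after it is made, because it can equilibrate with its cyclic hemiketal.
- Reduction of 10 and methylation of O8 are run in one carbonate-buffered flask. The reduced flavone is then present only as its 8-phenoxide, under excess dithionite, and is methylated there. The air-sensitive free diol is not liberated and no solvent change under argon is needed.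

## Structural features

The target is a flavonol: a benzene ring A fused to a 4-pyranone ring C (O1, C2, C3, C4, C4a, C8a), with a 4-hydroxyphenyl ring B on C2. Ring A is fully substituted. C5 carries a hydroxyl hydrogen-bonded to the C4 carbonyl, and C6, C7 and C8 carry methoxy groups, so that with O1 on C8a five oxygen atoms stand in a row on one benzene ring. There is no stereocentre. The fragile parts are the free 3-hydroxy-4-pyranone (easily oxidised in base), the electron-rich ring A (easily over-oxidised or demethylated) and any 5,8-dihydroxy intermediate on the way. The real difficulty is the oxygen pattern and not the skeleton: four neighbouring ring A oxygens must be told apart, ring C must close onto the correct ortho position, and C3 must bear oxygen. The key step uses the para relation of O5 and O8 on ring A. With C6 and C7 methylated, ring A is a masked 5,8-quinone whose only hydrogen-bearing carbon is C8a. In that quinone C8a is the beta carbon of both the C5 carbonyl and the C4 ketone, so the enol oxygen that is to become O1 can add there.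

## Logic of the disconnections

**12 to 11.** The two O–benzyl bonds at O3 and O4' are cut. Hydrogenolysis can remove them last without touching the three methyl ethers or the chelated O5–H, so the most easily oxidised enol and phenol stay masked through every redox step. The forward step must only leave the C2=C3 bond of the pyranone unreduced.

**11 to 10.** The O8–CH3 bond is cut and ring A is returned to the quinone oxidation level. When 10 is reduced in carbonate, O8 appears as a phenoxide while O5–H stays tied to the C4 carbonyl by a hydrogen bond, so the two oxygens differ. The forward step must methylate once, at O8 only, and must keep the reduced ring from being reoxidised. Running both operations in one flask under excess reductant meets the second demand.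

**10 to 7 (through 9 and 8).** The O1–C8a bond is cut, which opens ring C and returns ring A to a hydroquinone with a single C–H. This is a large simplification: 7 is an acyclic 1,3-diketone in which all four ring A oxygens are present and already differentiated two by two. The forward step must oxidise before any ring closure, must close through the enol oxygen and not through the ortho hydroxyl, and must not oxidise the enol, ring B or the benzyl ethers. An electrode held at the low potential of a hydroquinone meets the last demand.

**7 to 5 and 6.** The bond between the central diketone carbon (future C3) and the aroyl carbon (future C2) is cut, a Claisen disconnection. Ring B arrives as an acid chloride and the C3 oxygen is already in place, so no late oxidation at C3 is needed. The forward step must acylate at carbon in the presence of two phenoxides and be worked up without strong acid.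

**5 to 3 (through 4).** The two free hydroxyls are traced back to methyl ethers. In 3 only one pair of methoxy groups is para, and it is exactly the pair to be unveiled, so oxidative demethylation to 4 followed by reduction selects them without a protecting-group step. The oxidant must give the para-quinone and spare the benzyl ether, and 4 must be reduced before it reacts with water.

**3 to 1 and 2.** The aryl–carbonyl bond (future C4a–C4) is cut. Compound 1 is symmetric, with two equivalent C–H positions each next to a methoxy group, so lithiation and acylation by 2 install the side chain in one operation. The forward step needs mono-lithiation and a single addition to the acyl donor.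

## Other disconnections considered

**Alternative 1:** The cut removes both bonds from ring A to the three-carbon unit, C8a–O1 and C4a–C4. Ring A arrives as an aryne and the rest as a carboxylic acid.

- Forward key step: CsF would release the symmetric aryne from 2,3,4,5-tetramethoxy-6-(trimethylsilyl)phenyl trifluoromethanesulfonate A2. The carboxylate of (Z)-2-(benzyloxy)-3-[4-(benzyloxy)phenyl]prop-2-enoic acid A3 adds through oxygen, the aryl anion attacks the ester carbonyl, and the four-membered adduct opens. The product is (Z)-2-(benzyloxy)-3-[4-(benzyloxy)phenyl]-1-(2-hydroxy-3,4,5,6-tetramethoxyphenyl)prop-2-en-1-one A1.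
- In its favour: the aryne is symmetric, so no regiochemical question arises. Two bonds form in one convergent step. Ring A never changes oxidation level. Insertion of arynes into the C–O bond of carboxylic acids is a known reaction type, so on precedent for the key step this alternative is the better of the two.
- Against it here: A2 needs several steps of its own. Protonation of the aryl anion by the acid, giving a plain aryl ester, is the usual competitor of the acyl shift, and here the anion is flanked by a methoxy group. A1 is still an open chalcone, so ring C needs a separate oxidative O1–C2 closure, followed by chelation-controlled cleavage of the C5 methyl ether and debenzylation.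
- Comparison: on structure, Alternative 1 uses the symmetry of the tetramethoxy ring, while the chosen plan uses the para relation of O5 and O8. Differentiating O5 by chelation-controlled demethylation is as well founded as the chelation-controlled methylation of the chosen plan, so the two are equal on that point. On step economy the chosen plan is shorter (six steps against roughly ten).

**Alternative 2:** The cut is at C3–C4 and O1–C2.

- Forward key step: 2-hydroxy-3,4,5,6-tetramethoxybenzaldehyde A5 and (E)-2-[4-(benzyloxy)phenyl]ethenylboronic acid A6 would condense under catalytic HNBn2. The phenol-bound boronate delivers the alkenyl group to the iminium carbon, the amine leaves to give an ortho-quinone methide, and a 6π electrocyclisation closes ring C. The product is racemic 2-[4-(benzyloxy)phenyl]-5,6,7,8-tetramethoxy-2H-chromene A4.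
- In its favour: the conditions are mild and catalytic, two bonds and ring C form in one step, and the reaction type is known for 2H-chromenes. On mildness and precedent of the key step it is the better of the two.
- Against it here: ring C arrives three oxidation levels too low. C4 must become a ketone, C3 must gain oxygen and C2 must become sp2, all by oxidations on a molecule whose tetramethoxy ring A is itself easily oxidised. The C2 stereocentre of A4 is formed only to be destroyed. The formyl group of A5 sits between a hydroxyl and a methoxy group on an electron-rich ring, which should slow iminium formation and alkenyl transfer. The C5 methyl ether still has to be cleaved selectively.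
- Comparison: on mechanism the alternative is safer at the ring-closing step, but riskier afterwards. The chosen plan delivers ring C at the final oxidation level with O3 in place. On step economy the chosen plan is clearly ahead.

**Alternative 3:** The cut is at C4–C4a.

- Forward key step: (Z)-3-[4-(benzyloxy)phenyl]-3-(2,3,4,5-tetramethoxyphenoxy)prop-2-enoic acid A8 would be made by conjugate addition of 2,3,4,5-tetramethoxyphenol A9 to ethyl 3-[4-(benzyloxy)phenyl]prop-2-ynoate A10 and hydrolysis. It is activated with (CF3CO)2O, and the acylium carbon attacks the one free ring A carbon. The product is 2-[4-(benzyloxy)phenyl]-5,6,7,8-tetramethoxy-4H-chromen-4-one A7.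
- In its favour: this is an intramolecular Friedel–Crafts acylation of a very electron-rich ring with a single open position, a known and dependable flavone closure. Ring A undergoes no redox chemistry, and the pyranone forms at the correct oxidation level. On reliability of the ring closure it is the better of the two.
- Against it here: A7 has no oxygen at C3. A separate C3 hydroxylation of a 5-methoxyflavone is needed, which is the weakest kind of step in flavonol synthesis. The strongly acidic acylation medium may attack the aryl benzyl ether. Only the Z acid can close. Selective C5 demethylation and debenzylation still follow.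
- Comparison: on structure the chosen plan carries O3 from the first step, while Alternative 3 leaves it to the end. On step economy the alternative needs about nine steps against six.

Key step: step 4

## Route

Step 1
Reactants: 1 1,2,3,4-tetramethoxybenzene; 2 2-(benzyloxy)-N-methoxy-N-methylacetamide
Product: 3 2-(benzyloxy)-1-(2,3,4,5-tetramethoxyphenyl)ethan-1-one
Conditions: 1, n-BuLi, TMEDA, THF, 0 °C; then 2, −78 to 0 °C; cold 1 M HCl
Reagents that add atoms: none
Why: Directed ortho-lithiation followed by Weinreb amide acylation; the two free positions of 1 are equivalent and each lies next to a methoxy group, and the chelated tetrahedral adduct holds until the quench, so the ketone is not attacked a second time.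

Step 2
Reactants: 3 2-(benzyloxy)-1-(2,3,4,5-tetramethoxyphenyl)ethan-1-one
Product: 5 2-(benzyloxy)-1-(2,5-dihydroxy-3,4-dimethoxyphenyl)ethan-1-one, via acylquinone 4 (not isolated)
Conditions: (NH4)2Ce(NO3)6 (2.5 equiv), MeCN/H2O, 0 °C; extraction into EtOAc; then aq. Na2S2O4, rt
Reagents that add atoms: water, O
Why: Oxidative demethylation of a para-dimethoxyarene by tetravalent cerium, then quinone-to-hydroquinone reduction; only the methoxy groups at C2 and C5 of the aryl ring are para to each other, so water attacks there and two methanol are lost, and the reactive acylquinone 4 is reduced at once by dithionite while the benzyl ether is left alone at 0 °C.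

Step 3
Reactants: 5 2-(benzyloxy)-1-(2,5-dihydroxy-3,4-dimethoxyphenyl)ethan-1-one; 6 4-(benzyloxy)benzoyl chloride
Product: 7 2-(benzyloxy)-3-[4-(benzyloxy)phenyl]-1-(2,5-dihydroxy-3,4-dimethoxyphenyl)propane-1,3-dione (racemic; enolisable)
Conditions: LiN(SiMe3)2 (4.2 equiv), THF, −78 to −10 °C; then 6 (1.0 equiv), −78 °C to rt; cold aq. NaH2PO4; Ar
Reagents that add atoms: none
Why: Claisen-type C-acylation of the lithium polyanion of an ortho-hydroxyaryl ketone (the one-flask form of the Baker–Venkataraman synthesis); the enolate carbon is the most nucleophilic site of the trianion, any ester formed at the ortho oxygen is carried to the same diketone by acyl shift, and the new sp3 carbon is racemic and enolisable and becomes sp2 in step 4.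

Step 4
Reactants: 7 2-(benzyloxy)-3-[4-(benzyloxy)phenyl]-1-(2,5-dihydroxy-3,4-dimethoxyphenyl)propane-1,3-dione
Product: 10 3-(benzyloxy)-2-[4-(benzyloxy)phenyl]-6,7-dimethoxy-4H-chromene-4,5,8-trione, via acylquinone 8 (not isolated), via 5,8-dihydroxyflavone 9 (not isolated)
Conditions: graphite anode, Pt cathode, divided cell; MeCN/aq. phosphate buffer (pH 7) 3:1, LiClO4; constant current, 4 F/mol, rt, Ar
Reagents that add atoms: none
Why: Proposed new method: the anode removes two electrons and two protons from the hydroquinone of 7 to give acylquinone 8, whose only C–H ring carbon (the future C8a) is beta to both the C5 carbonyl and the C4 ketone; the enol or enolate oxygen on the carbon bearing ring B adds to it (oxa-Michael addition, equally an oxa-6π closure), tautomerisation gives hydroquinone 9, and 9, which carries one more oxygen donor than 7, should be oxidised further at the anode or by 8 in solution to quinone 10, so that four faradays per mole are consumed. The closest known reaction type is the anodic oxidation of hydroquinones and catechols in buffered aqueous acetonitrile with Michael addition of 1,3-dicarbonyl compounds or other nucleophiles to the quinone formed at the electrode (electron transfer, chemical step, electron transfer); here the nucleophile is tethered and reacts through oxygen. Ring C closes in the 6-endo-trig mode, and no stereocentre is formed, since the racemic centre of 7 becomes the sp2 carbon C3. Site selectivity rests on the substitution pattern, because the other three quinone ring carbons carry the acyl group or methoxy groups; attack through the central carbon would need a four-membered ring and addition to the C5 carbonyl gives only a reversible hemiketal. The competing ordinary cyclodehydration through the ortho hydroxyl needs acid and should be slow at pH 7, and once 8 has formed that oxygen is a carbonyl and cannot act as the nucleophile, so it is kept as O5. A hydroquinone is oxidised far below the potentials of the benzyl ethers, ring B and the diketone enol, which secures chemoselectivity at the electrode.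

Step 5
Reactants: 10 3-(benzyloxy)-2-[4-(benzyloxy)phenyl]-6,7-dimethoxy-4H-chromene-4,5,8-trione
Product: 11 3-(benzyloxy)-2-[4-(benzyloxy)phenyl]-5-hydroxy-6,7,8-trimethoxy-4H-chromen-4-one
Conditions: 10 in degassed THF added to aq. Na2S2O4 (3 equiv), Na2CO3 (6 equiv), Bu4NBr (10 mol %), THF/H2O 1:1, 0 °C to rt, Ar; then Me2SO4 (1.5 equiv), rt; aq. NH3 quench
Reagents that add atoms: dimethyl sulfate, COS(=O)(=O)OC
Why: One-flask reductive methylation of a quinone (dithionite reduction under phase-transfer conditions, then Williamson etherification); in carbonate the reduced flavone appears directly as its 8-phenoxide, while the C5 hydroxyl stays protonated and hydrogen-bonded to the C4 carbonyl, so a small excess of Me2SO4 should etherify O8 only. The excess dithionite keeps the phenoxide from being reoxidised until it is methylated.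

Step 6
Reactants: 11 3-(benzyloxy)-2-[4-(benzyloxy)phenyl]-5-hydroxy-6,7,8-trimethoxy-4H-chromen-4-one
Product: 12 3,5-dihydroxy-2-(4-hydroxyphenyl)-6,7,8-trimethoxy-4H-chromen-4-one (3,5,4'-trihydroxy-6,7,8-trimethoxyflavone)
Conditions: H2 (1 atm), 10% Pd/C, EtOAc/MeOH, rt
Reagents that add atoms: none
Why: Hydrogenolysis of the enol benzyl ether at O3 and the aryl benzyl ether at O4' over Pd/C; the methyl ethers, the chelated phenol and the conjugated C2=C3 bond of the flavone should not be reduced under these mild conditions.

## Compound list

1 | 1,2,3,4-tetramethoxybenzene | COc1ccc(OC)c(OC)c1OC | starting material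
2 | 2-(benzyloxy)-N-methoxy-N-methylacetamide | CON(C)C(=O)COCc1ccccc1 | starting material
3 | 2-(benzyloxy)-1-(2,3,4,5-tetramethoxyphenyl)ethan-1-one | COc1cc(C(=O)COCc2ccccc2)c(OC)c(OC)c1OC | intermediate
4 | 2-[2-(benzyloxy)acetyl]-5,6-dimethoxycyclohexa-2,5-diene-1,4-dione (acylquinone; not isolated) | COC1=C(OC)C(=O)C(C(=O)COCc2ccccc2)=CC1=O | intermediate
5 | 2-(benzyloxy)-1-(2,5-dihydroxy-3,4-dimethoxyphenyl)ethan-1-one | COc1c(O)cc(C(=O)COCc2ccccc2)c(O)c1OC | intermediate
6 | 4-(benzyloxy)benzoyl chloride | O=C(Cl)c1ccc(OCc2ccccc2)cc1 | starting material
7 | 2-(benzyloxy)-3-[4-(benzyloxy)phenyl]-1-(2,5-dihydroxy-3,4-dimethoxyphenyl)propane-1,3-dione (racemic; enolisable) | COc1c(OC)c(O)c(C(=O)C(OCc2ccccc2)C(=O)c2ccc(OCc3ccccc3)cc2)cc1O | intermediate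
8 | 2-{2-(benzyloxy)-3-[4-(benzyloxy)phenyl]-3-oxopropanoyl}-5,6-dimethoxycyclohexa-2,5-diene-1,4-dione (acylquinone; racemic; not isolated) | COC1=C(OC)C(=O)C(C(=O)C(OCc2ccccc2)C(=O)c2ccc(OCc3ccccc3)cc2)=CC1=O | intermediate
9 | 3-(benzyloxy)-2-[4-(benzyloxy)phenyl]-5,8-dihydroxy-6,7-dimethoxy-4H-chromen-4-one (5,8-dihydroxyflavone; not isolated) | COc1c(OC)c(O)c2c(=O)c(OCc3ccccc3)c(-c3ccc(OCc4ccccc4)cc3)oc2c1O | intermediate
10 | 3-(benzyloxy)-2-[4-(benzyloxy)phenyl]-6,7-dimethoxy-4H-chromene-4,5,8-trione | COC1=C(OC)C(=O)C2=C(C1=O)C(=O)C(OCc3ccccc3)=C(c3ccc(OCc4ccccc4)cc3)O2 | intermediate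
11 | 3-(benzyloxy)-2-[4-(benzyloxy)phenyl]-5-hydroxy-6,7,8-trimethoxy-4H-chromen-4-one | COc1c(OC)c(O)c2c(=O)c(OCc3ccccc3)c(-c3ccc(OCc4ccccc4)cc3)oc2c1OC | intermediate
12 | 3,5-dihydroxy-2-(4-hydroxyphenyl)-6,7,8-trimethoxy-4H-chromen-4-one | COc1c(OC)c(O)c2c(=O)c(O)c(-c3ccc(O)cc3)oc2c1OC | target

## Step count and risks

Total step count: 6. Longest linear sequence: 6 steps (1 to 3 to 5 to 7 to 10 to 11 to 12); 2 and 6 enter as purchased reagents.

**Step 4 (key step, proposed new method).**
- What may go wrong: cyclodehydration of 7 through its ortho hydroxyl before oxidation, which would fix the wrong ring A pattern; capture of 8 by water or buffer at the free ring carbon in competition with the tethered enol; passivation of the anode by film formation or over-oxidation of the product. If only the electrode process fails, 8 could be generated with Ag2O in dry CH2Cl2 and left to cyclise.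
- Fallback (known chemistry, from 3 back to the route at 12): this changes the approach and makes the same O1–C8a bond by cross-coupling. Ring bromination of 3 with NBS in MeCN at its one free ring position would give 2-(benzyloxy)-1-(2-bromo-3,4,5,6-tetramethoxyphenyl)ethan-1-one F1. Claisen acylation of its lithium enolate (LiN(SiMe3)2, THF, −78 °C) with 6 would give 2-(benzyloxy)-3-[4-(benzyloxy)phenyl]-1-(2-bromo-3,4,5,6-tetramethoxyphenyl)propane-1,3-dione F2. Intramolecular Ullmann-type O-arylation of the enolate (CuI, 1,10-phenanthroline, Cs2CO3, DMF, 100 °C), a known flavone synthesis from 1-(2-haloaryl)-1,3-diketones, would give 3-(benzyloxy)-2-[4-(benzyloxy)phenyl]-5,6,7,8-tetramethoxy-4H-chromen-4-one F3. BCl3 in CH2Cl2 (−78 to 0 °C) should then remove both benzyl groups and, through chelation to the C4 carbonyl, only the C5 methyl group, arriving at 12.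

**Step 2.**
- What may go wrong: slow electron transfer from the acyl-deactivated ring, attack of water at neighbouring methoxy carbons leading to an ortho-quinone, or hydration of 4 before it is reduced.
- Fallback (from 1 back to 5): the hydroquinone oxygens are unveiled by acetal hydrolysis instead of oxidative demethylation. Oxidation of 1 itself with (NH4)2Ce(NO3)6, a well-behaved case, would give 2,3-dimethoxycyclohexa-2,5-diene-1,4-dione F4. Dithionite reduction would give 2,3-dimethoxybenzene-1,4-diol F5, which is protected without purification (MOMCl, i-Pr2NEt, CH2Cl2) as 2,3-dimethoxy-1,4-bis(methoxymethoxy)benzene F6. Lithiation next to an acetal oxygen (n-BuLi, THF, 0 °C) and acylation with 2 would give 2-(benzyloxy)-1-[3,4-dimethoxy-2,5-bis(methoxymethoxy)phenyl]ethan-1-one F7. HCl in MeOH at rt should then release 5.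

**Step 3.**
- What may go wrong: aroylation of the remote phenoxide or double acylation in place of C-acylation, air oxidation of the trianion, or ring closure through the ortho hydroxyl if the quench is too acidic.
- Fallback (from 5 back to 7): the stepwise Baker–Venkataraman sequence. Compound 5 and 6 (2.2 equiv, pyridine) would give 2-[2-(benzyloxy)acetyl]-5,6-dimethoxy-1,4-phenylene bis[4-(benzyloxy)benzoate] F8. KOt-Bu in THF would shift the ortho aroyl group to carbon to give 5-{2-(benzyloxy)-3-[4-(benzyloxy)phenyl]-3-oxopropanoyl}-4-hydroxy-2,3-dimethoxyphenyl 4-(benzyloxy)benzoate F9. K2CO3 in MeOH/THF at 0 °C under Ar would cleave the remaining aryl ester to 7.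

**Step 5.**
- What may go wrong: attack of carbonate or hydroxide on the quinone before it is reduced, with loss of a ring methoxy group; consumption of Me2SO4 by sulfite, so that methylation stops short and the unreacted phenoxide is reoxidised on work-up; or loss of selectivity between the two ring A oxygens if the medium is too basic.
- Fallback (from 10 back to 11): the reduced ring is trapped in an air-stable, purifiable form before any base is used. Reductive acetylation (Zn, Ac2O, NaOAc) would give 3-(benzyloxy)-2-[4-(benzyloxy)phenyl]-6,7-dimethoxy-4-oxo-4H-chromene-5,8-diyl diacetate F10. K2CO3 and MeI in degassed MeOH/acetone would cleave the acetates in the closed flask and methylate the free O8 as it appears, giving 11.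

## Further compounds

F1 | step 4 | 2-(benzyloxy)-1-(2-bromo-3,4,5,6-tetramethoxyphenyl)ethan-1-one | COc1c(Br)c(C(=O)COCc2ccccc2)c(OC)c(OC)c1OC
F2 | step 4 | 2-(benzyloxy)-3-[4-(benzyloxy)phenyl]-1-(2-bromo-3,4,5,6-tetramethoxyphenyl)propane-1,3-dione (racemic) | COc1c(Br)c(C(=O)C(OCc2ccccc2)C(=O)c2ccc(OCc3ccccc3)cc2)c(OC)c(OC)c1OC
F3 | step 4 | 3-(benzyloxy)-2-[4-(benzyloxy)phenyl]-5,6,7,8-tetramethoxy-4H-chromen-4-one | COc1c(OC)c(OC)c2c(=O)c(OCc3ccccc3)c(-c3ccc(OCc4ccccc4)cc3)oc2c1OC
F4 | step 2 | 2,3-dimethoxycyclohexa-2,5-diene-1,4-dione | COC1=C(OC)C(=O)C=CC1=O
F5 | step 2 | 2,3-dimethoxybenzene-1,4-diol | COc1c(O)ccc(O)c1OC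
F6 | step 2 | 2,3-dimethoxy-1,4-bis(methoxymethoxy)benzene | COCOc1ccc(OCOC)c(OC)c1OC
F7 | step 2 | 2-(benzyloxy)-1-[3,4-dimethoxy-2,5-bis(methoxymethoxy)phenyl]ethan-1-one | COCOc1cc(C(=O)COCc2ccccc2)c(OCOC)c(OC)c1OC
F8 | step 3 | 2-[2-(benzyloxy)acetyl]-5,6-dimethoxy-1,4-phenylene bis[4-(benzyloxy)benzoate] | COc1c(OC(=O)c2ccc(OCc3ccccc3)cc2)cc(C(=O)COCc2ccccc2)c(OC(=O)c2ccc(OCc3ccccc3)cc2)c1OC
F9 | step 3 | 5-{2-(benzyloxy)-3-[4-(benzyloxy)phenyl]-3-oxopropanoyl}-4-hydroxy-2,3-dimethoxyphenyl 4-(benzyloxy)benzoate (racemic) | COc1c(OC(=O)c2ccc(OCc3ccccc3)cc2)cc(C(=O)C(OCc2ccccc2)C(=O)c2ccc(OCc3ccccc3)cc2)c(O)c1OC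
F10 | step 5 | 3-(benzyloxy)-2-[4-(benzyloxy)phenyl]-6,7-dimethoxy-4-oxo-4H-chromene-5,8-diyl diacetate | COc1c(OC)c(OC(C)=O)c2c(=O)c(OCc3ccccc3)c(-c3ccc(OCc4ccccc4)cc3)oc2c1OC(C)=O
A1 | alternative 1 | (Z)-2-(benzyloxy)-3-[4-(benzyloxy)phenyl]-1-(2-hydroxy-3,4,5,6-tetramethoxyphenyl)prop-2-en-1-one | COc1c(OC)c(OC)c(C(=O)/C(OCc2ccccc2)=C/c2ccc(OCc3ccccc3)cc2)c(O)c1OC
A2 | alternative 1 | 2,3,4,5-tetramethoxy-6-(trimethylsilyl)phenyl trifluoromethanesulfonate | COc1c(OC)c(OC)c([Si](C)(C)C)c(OS(=O)(=O)C(F)(F)F)c1OC
A3 | alternative 1 | (Z)-2-(benzyloxy)-3-[4-(benzyloxy)phenyl]prop-2-enoic acid | OC(=O)/C(OCc1ccccc1)=C/c1ccc(OCc2ccccc2)cc1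
A4 | alternative 2 | 2-[4-(benzyloxy)phenyl]-5,6,7,8-tetramethoxy-2H-chromene (racemic) | COc1c(OC)c(OC)c2c(c1OC)OC(c1ccc(OCc3ccccc3)cc1)C=C2
A5 | alternative 2 | 2-hydroxy-3,4,5,6-tetramethoxybenzaldehyde | COc1c(OC)c(OC)c(C=O)c(O)c1OC
A6 | alternative 2 | (E)-2-[4-(benzyloxy)phenyl]ethenylboronic acid | OB(O)/C=C/c1ccc(OCc2ccccc2)cc1
A7 | alternative 3 | 2-[4-(benzyloxy)phenyl]-5,6,7,8-tetramethoxy-4H-chromen-4-one | COc1c(OC)c(OC)c2c(=O)cc(-c3ccc(OCc4ccccc4)cc3)oc2c1OC
A8 | alternative 3 | (Z)-3-[4-(benzyloxy)phenyl]-3-(2,3,4,5-tetramethoxyphenoxy)prop-2-enoic acid | O=C(O)/C=C(/c1ccc(OCc2ccccc2)cc1)Oc1cc(OC)c(OC)c(OC)c1OC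
A9 | alternative 3 | 2,3,4,5-tetramethoxyphenol | COc1cc(O)c(OC)c(OC)c1OC
A10 | alternative 3 | ethyl 3-[4-(benzyloxy)phenyl]prop-2-ynoate | CCOC(=O)C#Cc1ccc(OCc2ccccc2)cc1
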